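The route rests on detaching ring A of unit 2 (the 5,7-dihydroxy half, doubly primed numbers) from O1'' and C4''. That ring is held through two adjacent carbons: C8a'' carries the ring oxygen, C4a'' the ketone carbon, and C4a'' is flanked on its other side by oxygenated C5'', which is the order in which a 3-alkoxyaryne accepts a nucleophile and an electrophile. One operation forms O1''–C8a'' and C4''–C4a'' and closes ring C of unit 2 without touching a stereocentre. The precursor is the benzylated unit 1 flavanone whose C3 bears the anti β-hydroxy methyl ester C3''H(CO2Me)–C2''H(OH)Ar, silylated in the flask so that no O–H proton quenches the aryl anion.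

Key step: step 11

Assumption: the magnesium-catalysed anti-aldol of an (S)-4-benzyloxazolidinone imide is taken to give the (α-R, β-S) adduct (chelated Z-enolate attacked opposite to the benzyl group). If the opposite sense were found, the (R)-auxiliary would be used. Flavanone numbering (C2, C3, C4 / C2'', C3'', C4'') is applied to the chain from step 2 on, and Ar = 4-(benzyloxy)phenyl.

Step 1
Reactants: 1 (4S)-4-benzyl-1,3-oxazolidin-2-one; 2 succinyl chloride
Product: 4 1,4-bis[(4S)-4-benzyl-2-oxo-1,3-oxazolidin-3-yl]butane-1,4-dione, via lithium oxazolidinide 3 (not isolated)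
Conditions: 1 (2 equiv), n-BuLi, THF, −78 °C; then 2, −78 → 0 °C
Reagents that add atoms: none
Why: N-acylation of the lithiated oxazolidinone at both acid chloride ends is the standard imide synthesis and creates no stereocentre.

Step 2
Reactants: 4 bis-imide; 5 4-(benzyloxy)benzaldehyde
Product: 7 (2R,3R)-1,4-bis[(4S)-4-benzyl-2-oxo-1,3-oxazolidin-3-yl]-2,3-bis{(S)-[4-(benzyloxy)phenyl](trimethylsilyloxy)methyl}butane-1,4-dione, via mono-adduct 6 (not isolated)
Conditions: 5 (3 equiv), MgCl2 (0.5 equiv), NaSbF6 (0.6 equiv), Et3N, TMSCl, EtOAc, rt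
Reagents that add atoms: chlorotrimethylsilane, C[Si](C)(C)Cl
Why: Evans magnesium-halide-catalysed direct anti-aldol, made for non-enolisable aromatic aldehydes: each chelated Z-enolate is attacked opposite to its own benzyl group, the anti adduct forms and silylation of the aldolate makes the addition irreversible, so the two identical (S)-auxiliaries should set C3 and C3'' as R and C2 and C2'' as S and turn 6 into the twofold-symmetric 7.

Step 3
Reactants: 7 bis-TMS ether
Product: 9 (2R,3R)-1,4-bis[(4S)-4-benzyl-2-oxo-1,3-oxazolidin-3-yl]-2,3-bis{(S)-[4-(benzyloxy)phenyl](tert-butyldimethylsilyloxy)methyl}butane-1,4-dione, via diol 8 (not isolated)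
Conditions: TFA (cat.), MeOH/CH2Cl2, 0 °C, evaporate; TBSOTf, 2,6-lutidine, CH2Cl2, −78 → 0 °C
Reagents that add atoms: tert-butyldimethylsilyl trifluoromethanesulfonate, CC(C)(C)[Si](C)(C)OS(=O)(=O)C(F)(F)F
Why: Acid methanolysis of the labile TMS ethers and immediate silylation (silyl ether exchange) installs groups that survive peroxide hydrolysis and an aryllithium; diol 8 is not stored because each hydroxyl is γ to the far imide, although lactonisation would have to build an all-cis trisubstituted butyrolactone and should be slow, and no stereocentre is touched.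

Step 4
Reactants: 9 bis-TBS bis-imide
Product: 10 (2R,3R)-2,3-bis{(S)-[4-(benzyloxy)phenyl](tert-butyldimethylsilyloxy)methyl}butanedioic acid
Conditions: LiOH, H2O2, THF/H2O, 0 °C → rt; Na2SO3; 1 M HCl
Reagents that add atoms: hydrogen peroxide (acting as LiOOH; one oxygen stays in each carboxyl group), OO
Why: Hydroperoxide hydrolysis of Evans imides attacks the exocyclic carbonyl even in hindered cases, does not enolise C3 or C3'' and returns the auxiliary.

Step 5
Reactants: 10 diacid
Product: 11 (3R,4R)-3,4-bis{(S)-[4-(benzyloxy)phenyl](tert-butyldimethylsilyloxy)methyl}oxolane-2,5-dione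
Conditions: DCC, CH2Cl2, 0 °C → rt
Reagents that add atoms: none
Why: Carbodiimide dehydration closes the five-membered anhydride, on which the (R,R)-diacid places its two large groups trans, the stable arrangement, so epimerisation has no driving force.

Step 6
Reactants: 12 4-bromo-3-fluorophenol
Product: 13 4-(benzyloxy)-1-bromo-2-fluorobenzene
Conditions: BnBr, K2CO3, DMF, rt
Reagents that add atoms: benzyl bromide, BrCc1ccccc1
Why: Williamson ether synthesis on a phenol.

Step 7
Reactants: 13 aryl bromide; 11 anhydride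
Product: 15 (2R,3R)-4-[4-(benzyloxy)-2-fluorophenyl]-2,3-bis{(S)-[4-(benzyloxy)phenyl](tert-butyldimethylsilyloxy)methyl}-4-oxobutanoic acid, via aryllithium 14 (not isolated)
Conditions: 13, n-BuLi, THF, −78 °C; cannulated into 11, THF, −78 °C; 1 M HCl
Reagents that add atoms: none
Why: Bromine–lithium exchange at −78 °C outruns loss of LiF, and acylation of an aryllithium by a cyclic anhydride stops at the ketone because the carboxylate stays attached and the hindered ketone is inert at this temperature; the two carbonyls of 11 are homotopic, so a single keto acid should result, and this step defines the unit 1 half (C4 ketone) and the unit 2 half (C4'' acid).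

Step 8
Reactants: 15 keto acid
Product: 17 methyl (2R,3S)-2-{(2S,3R)-7-(benzyloxy)-2-[4-(benzyloxy)phenyl]-4-oxo-3,4-dihydro-2H-chromen-3-yl}-3-[4-(benzyloxy)phenyl]-3-hydroxypropanoate, via flavanone acid 16 (not isolated)
Conditions: Bu4NF, THF, −20 → 0 °C; then MeI, 0 °C → rt
Reagents that add atoms: iodomethane, CI
Why: Fluoride desilylation followed by intramolecular nucleophilic aromatic substitution (addition–elimination through a six-membered ring) of the ortho-acyl-activated fluoride by the C2 alkoxide, with retention at C2; C4'' is kept as a carboxylate during closure because a methyl ester would be captured by the C2 alkoxide as a γ-lactone, the C2'' oxygen can reach the arene only through a seven-membered ring, C3 sits trans-diequatorial to the C2 aryl group, and the ammonium carboxylate is then O-alkylated by MeI.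

Step 9
Reactants: 18 3,5-bis(benzyloxy)phenol
Product: 19 3,5-bis(benzyloxy)-2-bromophenol
Conditions: NBS, CH2Cl2, −78 → 0 °C
Reagents that add atoms: N-bromosuccinimide, O=C1CCC(=O)N1Br
Why: Electrophilic aromatic bromination, directed ortho to the hydroxyl and para to a benzyloxy group, because the position between the two benzyloxy groups is more hindered.

Step 10
Reactants: 19 bromophenol
Product: 22 3,5-bis(benzyloxy)-2-(trimethylsilyl)phenyl trifluoromethanesulfonate, via silyl ether 20 (not isolated), via lithium phenoxide 21 (not isolated)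
Conditions: HMDS, THF, 65 °C, evaporate; n-BuLi, THF, −100 → −78 °C; Tf2O, −78 °C
Reagents that add atoms: hexamethyldisilazane, C[Si](C)(C)N[Si](C)(C)C; trifluoromethanesulfonic anhydride, O=S(=O)(OS(=O)(=O)C(F)(F)F)C(F)(F)F
Why: O-silylation, bromine–lithium exchange with retro-Brook 1,3-shift of silicon from oxygen to carbon, and triflation of the phenoxide form the standard sequence to ortho-silylaryl triflates and fix silicon on the carbon beside a benzyloxy group.

Step 11
Reactants: 17 β-hydroxy ester of the unit 1 flavanone; 22 ortho-silylaryl triflate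
Product: 25 (2S,3R,2''S,3''R)-7,4',5'',7'',4'''-pentakis(benzyloxy)-3,3''-biflavanone, via silyl ether 23 (not isolated), via aryne 24 (not isolated)
Conditions: HMDS, TMSCl (cat.), CH2Cl2, rt, evaporate; 22 (2 equiv), KF, 18-crown-6, THF, 0 °C → rt
Reagents that add atoms: none
Why: Proposed new method: fluoride removes the TMS group from the C2'' oxygen of 23 and from the arene carbon of 22 (loss of triflate then gives aryne 24), the proton-free alkoxide adds to the aryne carbon remote from the flanking benzyloxy group (the future C8a''), and the aryl anion formed at C4a'' attacks the methyl ester carbon C4'' and expels methoxide. The closest known reaction type is the fluoride-mediated annulation of arynes with methyl salicylates to xanthones, together with acyl-transfer insertions of arynes into carboxylic acids and β-lactams, whereas an aliphatic β-silyloxy ester has not been used as the partner. Ring C of unit 2 closes by a 6-exo-trig acyl substitution in which anion and ester sit on the same short chain. No stereocentre is formed and no bond to C2, C3, C3'' or C2'' is broken, so the configuration of 17 is carried over, and C3 and C3'' end in the thermodynamically preferred trans-diequatorial positions. Regioselectivity comes from the C5'' benzyloxy group, whose inductive pull distorts the triple bond so that attack comes at the far carbon and charge builds next to oxygen, while the C7'' group is too remote to matter. Selectivity for oxygen over the C3 enolate of unit 1, and for acylation over protonation, is sought by unmasking only the silyl ether in an aprotic medium (no O–H, no acetonitrile) at or below room temperature, with the excess of 22 consuming the liberated methoxide.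

Step 12
Reactants: 25 pentabenzyl ether
Product: 26 (2S,3R,2''S,3''R)-7,4',5'',7'',4'''-pentahydroxy-3,3''-biflavanone (CNP0138443.1)
Conditions: H2 (1 atm), 10% Pd/C, THF/MeOH, rt
Reagents that add atoms: none
Why: Catalytic hydrogenolysis cleaves aryl benzyl ethers under neutral conditions that neither enolise C3 and C3'' nor open the pyranone rings.

Compound list
1 | (4S)-4-benzyl-1,3-oxazolidin-2-one | O=C1N[C@@H](Cc2ccccc2)CO1 | starting material
2 | succinyl chloride | O=C(Cl)CCC(=O)Cl | starting material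
3 | N-lithio-(4S)-4-benzyl-1,3-oxazolidin-2-one | [Li]N1[C@@H](Cc2ccccc2)COC1=O | intermediate
4 | 1,4-bis[(4S)-4-benzyl-2-oxo-1,3-oxazolidin-3-yl]butane-1,4-dione | O=C(CCC(=O)N1[C@@H](Cc2ccccc2)COC1=O)N1[C@@H](Cc2ccccc2)COC1=O | intermediate
5 | 4-(benzyloxy)benzaldehyde | O=Cc1ccc(OCc2ccccc2)cc1 | starting material
6 | mono-adduct, (2R)-2-{(S)-Ar(trimethylsilyloxy)methyl} bis-imide | C[Si](C)(C)O[C@H](c1ccc(OCc2ccccc2)cc1)[C@H](C(=O)N1[C@@H](Cc2ccccc2)COC1=O)CC(=O)N1[C@@H](Cc2ccccc2)COC1=O | intermediate
7 | (2R,3R)-bis-imide with two (S)-Ar(trimethylsilyloxy)methyl groups | C[Si](C)(C)O[C@H](c1ccc(OCc2ccccc2)cc1)[C@H](C(=O)N1[C@@H](Cc2ccccc2)COC1=O)[C@@H](C(=O)N1[C@@H](Cc2ccccc2)COC1=O)[C@H](O[Si](C)(C)C)c1ccc(OCc2ccccc2)cc1 | intermediate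
8 | (2R,3R)-bis-imide with two (S)-Ar(hydroxy)methyl groups | O[C@H](c1ccc(OCc2ccccc2)cc1)[C@H](C(=O)N1[C@@H](Cc2ccccc2)COC1=O)[C@@H](C(=O)N1[C@@H](Cc2ccccc2)COC1=O)[C@H](O)c1ccc(OCc2ccccc2)cc1 | intermediate
9 | (2R,3R)-bis-imide with two (S)-Ar(tert-butyldimethylsilyloxy)methyl groups | CC(C)(C)[Si](C)(C)O[C@H](c1ccc(OCc2ccccc2)cc1)[C@H](C(=O)N1[C@@H](Cc2ccccc2)COC1=O)[C@@H](C(=O)N1[C@@H](Cc2ccccc2)COC1=O)[C@H](O[Si](C)(C)C(C)(C)C)c1ccc(OCc2ccccc2)cc1 | intermediate
10 | (2R,3R)-2,3-bis{(S)-Ar(tert-butyldimethylsilyloxy)methyl}butanedioic acid | CC(C)(C)[Si](C)(C)O[C@H](c1ccc(OCc2ccccc2)cc1)[C@H](C(=O)O)[C@@H](C(=O)O)[C@H](O[Si](C)(C)C(C)(C)C)c1ccc(OCc2ccccc2)cc1 | intermediate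
11 | (3R,4R)-3,4-bis{(S)-Ar(tert-butyldimethylsilyloxy)methyl}oxolane-2,5-dione | O=C1OC(=O)[C@@H]([C@H](O[Si](C)(C)C(C)(C)C)c2ccc(OCc3ccccc3)cc2)[C@@H]1[C@H](O[Si](C)(C)C(C)(C)C)c1ccc(OCc2ccccc2)cc1 | intermediate
12 | 4-bromo-3-fluorophenol | Oc1ccc(Br)c(F)c1 | starting material
13 | 4-(benzyloxy)-1-bromo-2-fluorobenzene | Fc1cc(OCc2ccccc2)ccc1Br | intermediate
14 | [4-(benzyloxy)-2-fluorophenyl]lithium | [Li]c1ccc(OCc2ccccc2)cc1F | intermediate
15 | (2R,3R)-4-[4-(benzyloxy)-2-fluorophenyl]-2,3-bis{(S)-Ar(tert-butyldimethylsilyloxy)methyl}-4-oxobutanoic acid | CC(C)(C)[Si](C)(C)O[C@H](c1ccc(OCc2ccccc2)cc1)[C@H](C(=O)c1ccc(OCc2ccccc2)cc1F)[C@@H](C(=O)O)[C@H](O[Si](C)(C)C(C)(C)C)c1ccc(OCc2ccccc2)cc1 | intermediate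
16 | (2R,3S)-2-{(2S,3R)-7-(benzyloxy)-2-Ar-4-oxochroman-3-yl}-3-Ar-3-hydroxypropanoic acid | O=C1c2ccc(OCc3ccccc3)cc2O[C@H](c2ccc(OCc3ccccc3)cc2)[C@H]1[C@@H](C(=O)O)[C@H](O)c1ccc(OCc2ccccc2)cc1 | intermediate
17 | methyl ester of 16 (precursor of the key step) | O=C1c2ccc(OCc3ccccc3)cc2O[C@H](c2ccc(OCc3ccccc3)cc2)[C@H]1[C@@H](C(=O)OC)[C@H](O)c1ccc(OCc2ccccc2)cc1 | intermediate
18 | 3,5-bis(benzyloxy)phenol | Oc1cc(OCc2ccccc2)cc(OCc2ccccc2)c1 | starting material
19 | 3,5-bis(benzyloxy)-2-bromophenol | Oc1cc(OCc2ccccc2)cc(OCc2ccccc2)c1Br | intermediate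
20 | [3,5-bis(benzyloxy)-2-bromophenoxy]trimethylsilane | C[Si](C)(C)Oc1cc(OCc2ccccc2)cc(OCc2ccccc2)c1Br | intermediate
21 | lithium 3,5-bis(benzyloxy)-2-(trimethylsilyl)phenoxide | [Li]Oc1cc(OCc2ccccc2)cc(OCc2ccccc2)c1[Si](C)(C)C | intermediate
22 | 3,5-bis(benzyloxy)-2-(trimethylsilyl)phenyl trifluoromethanesulfonate | C[Si](C)(C)c1c(OCc2ccccc2)cc(OCc2ccccc2)cc1OS(=O)(=O)C(F)(F)F | intermediate
23 | C2''-O-trimethylsilyl ether of 17 | O=C1c2ccc(OCc3ccccc3)cc2O[C@H](c2ccc(OCc3ccccc3)cc2)[C@H]1[C@@H](C(=O)OC)[C@H](O[Si](C)(C)C)c1ccc(OCc2ccccc2)cc1 | intermediate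
24 | 3,5-bis(benzyloxy)benzyne | C1#CC(OCc2ccccc2)=CC(OCc2ccccc2)=C1 | intermediate
25 | (2S,3R,2''S,3''R)-7,4',5'',7'',4'''-pentakis(benzyloxy)-3,3''-biflavanone | O=C1c2ccc(OCc3ccccc3)cc2O[C@H](c2ccc(OCc3ccccc3)cc2)[C@H]1[C@H]1C(=O)c2c(OCc3ccccc3)cc(OCc3ccccc3)cc2O[C@@H]1c1ccc(OCc2ccccc2)cc1 | intermediate
26 | (2S,3R,2''S,3''R)-7,4',5'',7'',4'''-pentahydroxy-3,3''-biflavanone (CNP0138443.1) | O=C1c2ccc(O)cc2O[C@H](c2ccc(O)cc2)[C@H]1[C@H]1C(=O)c2c(O)cc(O)cc2O[C@@H]1c1ccc(O)cc1 | target

Total step count: 12. Longest linear sequence: 9 (steps 1, 2, 3, 4, 5, 7, 8, 11, 12).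

Steps most likely to fail

Step 11. The aryl anion may be protonated or silylated before it reaches the ester. The unmasked C2'' alkoxide may fragment by retro-aldol cleavage or eliminate. The basic medium may also open ring C of unit 1 through its C3 enolate. Fallback: the same two bonds are made one after the other by known reactions, setting out from 17.
- A copper-promoted Chan–Lam etherification of the C2'' hydroxyl with commercial [3,5-bis(benzyloxy)phenyl]boronic acid (Cu(OAc)2, DMAP, 4 Å molecular sieves, O2, CH2Cl2, rt) would give the aryl ether ester F1 with retention at C2''.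
- Me3SnOH in 1,2-dichloroethane at 80 °C would cleave the methyl ester without strong base to the aryl ether acid F2.
- Trifluoroacetic anhydride in CH2Cl2 at 0 °C would close ring C of unit 2 by intramolecular Friedel–Crafts acylation at either of the two equivalent positions ortho to O1''. This returns the route to 25.

Step 2. The second addition has to occur at a carbon next to a fully branched neighbour, and the auxiliary has to override the bias of the centres already set. The reaction may therefore stall at 6 or show poor facial selectivity in the second addition. Fallback: the C3–C3'' bond is made last, by oxidative homocoupling of a ring-locked enolate, so that each new centre is controlled by its own ring. The fallback sets out from 5.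
- A catalytic enantioselective Reformatsky reaction (methyl iodoacetate, Me2Zn, a BINOL-type ligand of the hand that gives the S carbinol) would give the hydroxy ester F3.
- LiOH would give the hydroxy acid F4.
- Acid-catalysed acetalisation with pivalaldehyde would give the cis-dioxanone F5.
- LDA at −78 °C followed by CuCl2 would couple two enolates, each anti to its own aryl group, to the dimer F6. F6 already holds the 2S,3R,3''R,2''S array, and the heterochiral pairing would be a separable diastereomer.
- LiOH would open both acylals to the dihydroxy diacid F7, kept as its dilithium salt.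
- TBSOTf/2,6-lutidine, followed by K2CO3 in aqueous MeOH to cleave the silyl esters, would return the route to 10.

Step 8. The β-oxygenated aryl ketone may lose silanolate by E1cB elimination. After desilylation it may also undergo retro-aldol and re-aldol scrambling of C2 before the fluoride is displaced. Fallback: ring C of unit 1 is closed by cross-coupling through a palladium alkoxide instead of a free aldolate, setting out from 11.
- The anhydride is opened with the arylmagnesium reagent made by iodine–magnesium exchange (iPrMgCl·LiCl, THF, −40 °C) from 4-(benzyloxy)-2-bromo-1-iodobenzene F8, itself obtained from commercial 3-bromo-4-iodophenol, BnBr and K2CO3. This would give the bromo keto acid F9.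
- Buffered HF·pyridine would free the dihydroxy bromo keto acid F10 without generating an alkoxide, and F10 would be used at once.
- A Buchwald–Hartwig-type intramolecular C–O coupling (Pd(OAc)2, a bulky di-tert-butylbiarylphosphine, Cs2CO3, toluene, 50 °C) would deliver 16. This is methylated as in step 8 to 17.

Further compounds
F1 | step 11 | methyl (2R,3S)-2-{(2S,3R)-7-(benzyloxy)-2-Ar-4-oxochroman-3-yl}-3-Ar-3-[3,5-bis(benzyloxy)phenoxy]propanoate | O=C1c2ccc(OCc3ccccc3)cc2O[C@H](c2ccc(OCc3ccccc3)cc2)[C@H]1[C@@H](C(=O)OC)[C@H](Oc1cc(OCc2ccccc2)cc(OCc2ccccc2)c1)c1ccc(OCc2ccccc2)cc1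
F2 | step 11 | carboxylic acid of F1 | O=C1c2ccc(OCc3ccccc3)cc2O[C@H](c2ccc(OCc3ccccc3)cc2)[C@H]1[C@@H](C(=O)O)[C@H](Oc1cc(OCc2ccccc2)cc(OCc2ccccc2)c1)c1ccc(OCc2ccccc2)cc1
F3 | step 2 | methyl (S)-3-[4-(benzyloxy)phenyl]-3-hydroxypropanoate | COC(=O)C[C@H](O)c1ccc(OCc2ccccc2)cc1
F4 | step 2 | (S)-3-[4-(benzyloxy)phenyl]-3-hydroxypropanoic acid | OC(=O)C[C@H](O)c1ccc(OCc2ccccc2)cc1
F5 | step 2 | (2R,6S)-6-[4-(benzyloxy)phenyl]-2-tert-butyl-1,3-dioxan-4-one | CC(C)(C)[C@H]1OC(=O)C[C@@H](c2ccc(OCc3ccccc3)cc2)O1
F6 | step 2 | (2R,2'R,5R,5'R,6S,6'S)-6,6'-bis[4-(benzyloxy)phenyl]-2,2'-di-tert-butyl-5,5'-bi(1,3-dioxane)-4,4'-dione | CC(C)(C)[C@H]1OC(=O)[C@H]([C@H]2C(=O)O[C@H](C(C)(C)C)O[C@@H]2c2ccc(OCc3ccccc3)cc2)[C@@H](c2ccc(OCc3ccccc3)cc2)O1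
F7 | step 2 | (2R,3R)-2,3-bis{(S)-[4-(benzyloxy)phenyl](hydroxy)methyl}butanedioic acid | O[C@H](c1ccc(OCc2ccccc2)cc1)[C@H](C(=O)O)[C@@H](C(=O)O)[C@H](O)c1ccc(OCc2ccccc2)cc1
F8 | step 8 | 4-(benzyloxy)-2-bromo-1-iodobenzene | Brc1cc(OCc2ccccc2)ccc1I
F9 | step 8 | (2R,3R)-4-[4-(benzyloxy)-2-bromophenyl]-2,3-bis{(S)-Ar(tert-butyldimethylsilyloxy)methyl}-4-oxobutanoic acid | CC(C)(C)[Si](C)(C)O[C@H](c1ccc(OCc2ccccc2)cc1)[C@H](C(=O)c1ccc(OCc2ccccc2)cc1Br)[C@@H](C(=O)O)[C@H](O[Si](C)(C)C(C)(C)C)c1ccc(OCc2ccccc2)cc1
F10 | step 8 | (2R,3R)-4-[4-(benzyloxy)-2-bromophenyl]-2,3-bis{(S)-Ar(hydroxy)methyl}-4-oxobutanoic acid | O[C@H](c1ccc(OCc2ccccc2)cc1)[C@H](C(=O)c1ccc(OCc2ccccc2)cc1Br)[C@@H](C(=O)O)[C@H](O)c1ccc(OCc2ccccc2)cc1
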